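**Plan**

- Retrosynthesis cuts, in order: the O-methyl bond at C4 of ring A; then, in one operation, the ester C-O bond between the ring A carbonyl and the C4 oxygen of ring B together with the C1-C6 bond of ring A; last, the ester C-O bond between the ring B carbonyl and the C4 oxygen of ring C.
- Enabling feature: ring A carries oxygen at C2 and C4 and a methyl at C6 around the carbonyl-bearing C1, which is a 3,5,7-trioxooctanoyl chain folded C2 onto C7. Its di-ortho-flanked ester can therefore be made from an open, unhindered acylketene before the ring exists.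
- Forward: rings B and C both come from methyl orsellinate and are joined by a mixed-anhydride esterification. The eight-carbon chain is built on a dioxinone by two acetylations, joined to ring B, and ring A closes last; one O-methylation finishes.
- Stereochemistry: the target has no stereocentre and no stereogenic double bond; only regiochemistry has to be controlled.

Key step: step 9

**Route**

Step 1
Reactants: 1 methyl orsellinate (methyl 2,4-dihydroxy-6-methylbenzoate)
Product: 2 methyl 4-(benzyloxy)-2-hydroxy-6-methylbenzoate
Conditions: BnBr (1.05 equiv), K2CO3, acetone, reflux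
Reagents that add atoms: benzyl bromide, BrCc1ccccc1
Why: The C4 phenol is the more acidic, unchelated hydroxyl while the C2 phenol is hydrogen-bonded to the ester carbonyl, so a Williamson etherification with one equivalent of halide and a weak base should stop at the 4-O-benzyl ether.

Step 2
Reactants: 2 methyl 4-(benzyloxy)-2-hydroxy-6-methylbenzoate
Product: 3 methyl 4-(benzyloxy)-2-methoxy-6-methylbenzoate
Conditions: MeI (3 equiv), K2CO3, DMF, 50 °C
Reagents that add atoms: methyl iodide, CI
Why: With only the chelated C2 phenol left, excess methyl iodide in warm DMF should force the second Williamson etherification and install the ortho-methoxy group common to rings B and C.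

Step 3
Reactants: 3 methyl 4-(benzyloxy)-2-methoxy-6-methylbenzoate
Product: 4 methyl 4-hydroxy-2-methoxy-6-methylbenzoate (ring C phenol)
Conditions: H2 (1 atm), 10% Pd/C, EtOAc, rt
Reagents that add atoms: none
Why: Catalytic hydrogenolysis cleaves the benzyl aryl ether and leaves the methyl ester and the aryl methyl ether untouched.

Step 4
Reactants: 3 methyl 4-(benzyloxy)-2-methoxy-6-methylbenzoate
Product: 5 4-(benzyloxy)-2-methoxy-6-methylbenzoic acid (ring B acid)
Conditions: KOH, DMSO-H2O, 90 °C; then 1 M HCl, 0 °C
Reagents that add atoms: potassium hydroxide, [K+].[OH-]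
Why: Saponification of a di-ortho-substituted methyl benzoate is slow but proceeds with hydroxide in hot aqueous DMSO, and cold acidification should avoid decarboxylation of the electron-rich acid.

Step 5
Reactants: 5 4-(benzyloxy)-2-methoxy-6-methylbenzoic acid; 4 methyl 4-hydroxy-2-methoxy-6-methylbenzoate
Product: 7 methyl 4-{[4-(benzyloxy)-2-methoxy-6-methylbenzoyl]oxy}-2-methoxy-6-methylbenzoate, via mixed trifluoroacetic anhydride 6 (not isolated)
Conditions: (CF3CO)2O, PhMe, rt
Reagents that add atoms: none
Why: Trifluoroacetic anhydride converts the hindered, electron-rich acid into a mixed anhydride that ionises toward a stabilised acylium ion and acylates the phenol oxygen, the standard mixed-anhydride esterification for depsides.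

Step 6
Reactants: 7 methyl 4-{[4-(benzyloxy)-2-methoxy-6-methylbenzoyl]oxy}-2-methoxy-6-methylbenzoate
Product: 8 methyl 4-[(4-hydroxy-2-methoxy-6-methylbenzoyl)oxy]-2-methoxy-6-methylbenzoate (B-C phenol)
Conditions: H2 (1 atm), 10% Pd/C, EtOAc, rt
Reagents that add atoms: none
Why: Hydrogenolysis removes the benzyl ether while the aryl ester and the methyl ester are inert to H2 over Pd/C, which frees the C4 phenol of ring B.

Step 7
Reactants: 9 2,2,6-trimethyl-4H-1,3-dioxin-4-one; 10 acetyl chloride
Product: 11 6-(2-oxopropyl)-2,2-dimethyl-4H-1,3-dioxin-4-one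
Conditions: LiN(SiMe3)2, THF, -78 °C; then AcCl (0.5 equiv per dienolate), -78 °C; aq. NH4Cl
Reagents that add atoms: none
Why: The amide base removes a proton from the C6 methyl to give the extended dienolate, which undergoes Claisen-type C-acylation at its gamma carbon; the dienolate is kept in excess because the product is more acidic than the starting dioxinone.

Step 8
Reactants: 11 6-(2-oxopropyl)-2,2-dimethyl-4H-1,3-dioxin-4-one; 12 N-methoxy-N-methylacetamide
Product: 13 6-(2,4-dioxopentyl)-2,2-dimethyl-4H-1,3-dioxin-4-one (diketo-dioxinone)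
Conditions: LiN(iPr)2 (2.2 equiv), THF, -78 °C; then 12, -78 to -20 °C; cold 1 M HCl
Reagents that add atoms: none
Why: Double deprotonation gives a dianion whose last-formed terminal carbanion is the most nucleophilic site, and its acylation by the Weinreb amide stops at a chelated tetrahedral intermediate, so the dianion gamma-acylation should give the 1,3-diketone without over-addition.

Step 9
Reactants: 13 6-(2,4-dioxopentyl)-2,2-dimethyl-4H-1,3-dioxin-4-one; 8 B-C phenol
Product: 17 ring A dihydroxy tridepside (methyl 4-({4-[(2,4-dihydroxy-6-methylbenzoyl)oxy]-2-methoxy-6-methylbenzoyl}oxy)-2-methoxy-6-methylbenzoate), via acylketene 14 (not isolated), via aryl 3,5,7-trioxooctanoate 15 (not isolated), via cyclic aldol adduct 16 (not isolated)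
Conditions: 8 (concentrated), 13 (1.5 equiv, in portions), PhMe, 110 °C; concentrate; Et3N (cat.), CH2Cl2, rt; then CF3CO2H, rt
Reagents that add atoms: none
Why: Retro-(4+2) fragmentation of the dioxinone at 110 °C expels acetone and leaves a linear acylketene with an unhindered sp carbon, so the weakly nucleophilic C4 phenol of ring B adds and forms the A-B ester C-O bond as an aryl beta-keto ester. Amine base then enolises the doubly activated C2 methylene, which attacks the C7 methyl ketone in a 6-(enolexo)-exo-trig aldol that forms the ring A C1-C6 bond; acid removes the tertiary hydroxyl as the single molecule of water that must be lost, and enolisation of the two remaining ring ketones gives the resorcylate. The closest known reaction type is the thermolysis of diketo-dioxinones with capture of the acylketene by alcohols or phenols, followed by biomimetic aldol aromatisation. No stereocentre has to be controlled, since the two centres formed in 16 are erased on aromatisation. Capture by the phenol must outrun cyclisation of the ketene onto its own C5 enol oxygen, which a high concentration of 8 and an excess of 13 should secure. Carbon-carbon closure must also win over expulsion of the ring B phenoxide (pyrone or Claisen closure), which is favoured because C2 is the most acidic site of the chain and no alcohol or strong base is present; once ring A is aromatic its ester is shielded by the C2 hydroxyl and the C6 methyl.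

Step 10
Reactants: 17 ring A dihydroxy tridepside
Product: 18 methyl 4-({4-[(2-hydroxy-4-methoxy-6-methylbenzoyl)oxy]-2-methoxy-6-methylbenzoyl}oxy)-2-methoxy-6-methylbenzoate (target)
Conditions: MeI (1.05 equiv), K2CO3 (1.1 equiv), acetone, rt
Reagents that add atoms: methyl iodide, CI
Why: The C4 phenol of ring A is free and more acidic, whereas the C2 phenol is locked in a hydrogen bond to the ester carbonyl, so a Williamson methylation with one equivalent of methyl iodide under weak base should stop at the monomethyl ether.

**Compound list**

1 | methyl orsellinate (methyl 2,4-dihydroxy-6-methylbenzoate) | COC(=O)c1c(C)cc(O)cc1O | starting material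
2 | methyl 4-(benzyloxy)-2-hydroxy-6-methylbenzoate | COC(=O)c1c(C)cc(OCc2ccccc2)cc1O | intermediate
3 | methyl 4-(benzyloxy)-2-methoxy-6-methylbenzoate | COC(=O)c1c(C)cc(OCc2ccccc2)cc1OC | intermediate
4 | methyl 4-hydroxy-2-methoxy-6-methylbenzoate | COC(=O)c1c(C)cc(O)cc1OC | intermediate
5 | 4-(benzyloxy)-2-methoxy-6-methylbenzoic acid | OC(=O)c1c(C)cc(OCc2ccccc2)cc1OC | intermediate
6 | 4-(benzyloxy)-2-methoxy-6-methylbenzoic trifluoroacetic anhydride (formed in the flask) | O=C(OC(=O)C(F)(F)F)c1c(C)cc(OCc2ccccc2)cc1OC | intermediate
7 | methyl 4-{[4-(benzyloxy)-2-methoxy-6-methylbenzoyl]oxy}-2-methoxy-6-methylbenzoate | COC(=O)c1c(C)cc(OC(=O)c2c(C)cc(OCc3ccccc3)cc2OC)cc1OC | intermediate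
8 | methyl 4-[(4-hydroxy-2-methoxy-6-methylbenzoyl)oxy]-2-methoxy-6-methylbenzoate (B-C phenol) | COC(=O)c1c(C)cc(OC(=O)c2c(C)cc(O)cc2OC)cc1OC | intermediate
9 | 2,2,6-trimethyl-4H-1,3-dioxin-4-one | CC1=CC(=O)OC(C)(C)O1 | starting material
10 | acetyl chloride | CC(=O)Cl | starting material
11 | 6-(2-oxopropyl)-2,2-dimethyl-4H-1,3-dioxin-4-one | CC(=O)CC1=CC(=O)OC(C)(C)O1 | intermediate
12 | N-methoxy-N-methylacetamide | CC(=O)N(C)OC | starting material
13 | 6-(2,4-dioxopentyl)-2,2-dimethyl-4H-1,3-dioxin-4-one | CC(=O)CC(=O)CC1=CC(=O)OC(C)(C)O1 | intermediate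
14 | oct-1-ene-1,3,5,7-tetrone (acylketene, formed in the flask) | CC(=O)CC(=O)CC(=O)C=C=O | intermediate
15 | 3-methoxy-4-{[3-methoxy-4-(methoxycarbonyl)-5-methylphenoxy]carbonyl}-5-methylphenyl 3,5,7-trioxooctanoate (formed in the flask) | COC(=O)c1c(C)cc(OC(=O)c2c(C)cc(OC(=O)CC(=O)CC(=O)CC(C)=O)cc2OC)cc1OC | intermediate
16 | the corresponding aryl 2-hydroxy-2-methyl-4,6-dioxocyclohexane-1-carboxylate (aldol adduct, mixture of stereoisomers and enol forms, formed in the flask) | COC(=O)c1c(C)cc(OC(=O)c2c(C)cc(OC(=O)C3C(=O)CC(=O)CC3(C)O)cc2OC)cc1OC | intermediate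
17 | methyl 4-({4-[(2,4-dihydroxy-6-methylbenzoyl)oxy]-2-methoxy-6-methylbenzoyl}oxy)-2-methoxy-6-methylbenzoate | COC(=O)c1c(C)cc(OC(=O)c2c(C)cc(OC(=O)c3c(C)cc(O)cc3O)cc2OC)cc1OC | intermediate
18 | methyl 4-({4-[(2-hydroxy-4-methoxy-6-methylbenzoyl)oxy]-2-methoxy-6-methylbenzoyl}oxy)-2-methoxy-6-methylbenzoate | COC(=O)c1c(C)cc(OC(=O)c2c(C)cc(OC(=O)c3c(C)cc(OC)cc3O)cc2OC)cc1OC | target

**Summary**

Total step count: 10.
Longest linear sequence: 7 steps (steps 1, 2, 4, 5, 6, 9, 10); the dioxinone branch (steps 7, 8) and the ring C phenol (step 3) converge on it.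

**Steps most likely to fail**

Step 9. The acylketene may be consumed by attack of its own C5 enol oxygen (pyrone formation) before the phenol adds. During the base stage the open-chain aryl ester may also lose the ring B phenoxide through lactonisation, Claisen closure or reversion to the ketene. The fallback closes the ring first and makes the ester second. Setting out from 13, Et3N in CH2Cl2 should bring about the same C2-to-C7 aldol aromatisation with the dioxinone still intact, giving 7-hydroxy-2,2,5-trimethyl-4H-1,3-benzodioxin-4-one F1. Its only phenol is methylated (MeI, K2CO3, acetone) to 7-methoxy-2,2,5-trimethyl-4H-1,3-benzodioxin-4-one F2. Irradiation of F2 at 300 nm in CH2Cl2 in the presence of 8 expels acetone, and the ortho-quinone ketene 3-methoxy-5-methyl-6-(oxomethylidene)cyclohexa-2,4-dien-1-one F3 is captured by the ring B phenol, the known photochemical salicylate synthesis from benzodioxinones. The sequence comes back to the route at 18.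

Step 8. Proton exchange between the dianion and the enolisable amide or the product, O-acylation, or decomposition of the sensitive diketo-dioxinone on work-up may erode the acylation. The fallback forms the same carbon-carbon bond at a lower oxidation level. Setting out from 11, the same dianion is added to acetaldehyde, an aldol addition that outpaces enolisation, to give racemic 6-(4-hydroxy-2-oxopentyl)-2,2-dimethyl-4H-1,3-dioxin-4-one F4. Oxidation of the secondary alcohol with Dess-Martin periodinane in CH2Cl2 comes back to the route at 13.

Step 10. The hydrogen-bonded C2 phenol may be methylated as well, or the ring A phenoxide may trigger acyl transfer among the ester groups. The fallback installs the methyl ether before the A-B ester exists and joins ring A by a classical depside coupling. Setting out from 1, selective 4-O-methylation (MeI 1 equiv, K2CO3, acetone), well established on this simple monomer, gives methyl 2-hydroxy-4-methoxy-6-methylbenzoate F5. Benzylation of the chelated phenol (BnBr, K2CO3, DMF, 60 °C) gives methyl 2-(benzyloxy)-4-methoxy-6-methylbenzoate F6, and saponification (KOH, aqueous DMSO) gives 2-(benzyloxy)-4-methoxy-6-methylbenzoic acid F7. Trifluoroacetic anhydride in toluene converts F7 into 2-(benzyloxy)-4-methoxy-6-methylbenzoic trifluoroacetic anhydride F8, which acylates 8 to give the 2-O-benzyl tridepside F9. Hydrogenolysis (H2, Pd/C, EtOAc) comes back to the route at 18.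

**Further compounds**

F1 | step 9 | 7-hydroxy-2,2,5-trimethyl-4H-1,3-benzodioxin-4-one | Cc1cc(O)cc2OC(C)(C)OC(=O)c12
F2 | step 9 | 7-methoxy-2,2,5-trimethyl-4H-1,3-benzodioxin-4-one | COc1cc(C)c2C(=O)OC(C)(C)Oc2c1
F3 | step 9 | 3-methoxy-5-methyl-6-(oxomethylidene)cyclohexa-2,4-dien-1-one | O=C=C1C(C)=CC(OC)=CC1=O
F4 | step 8 | 6-(4-hydroxy-2-oxopentyl)-2,2-dimethyl-4H-1,3-dioxin-4-one (racemic) | CC(O)CC(=O)CC1=CC(=O)OC(C)(C)O1
F5 | step 10 | methyl 2-hydroxy-4-methoxy-6-methylbenzoate | COC(=O)c1c(C)cc(OC)cc1O
F6 | step 10 | methyl 2-(benzyloxy)-4-methoxy-6-methylbenzoate | COC(=O)c1c(C)cc(OC)cc1OCc1ccccc1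
F7 | step 10 | 2-(benzyloxy)-4-methoxy-6-methylbenzoic acid | OC(=O)c1c(C)cc(OC)cc1OCc1ccccc1
F8 | step 10 | 2-(benzyloxy)-4-methoxy-6-methylbenzoic trifluoroacetic anhydride | O=C(OC(=O)C(F)(F)F)c1c(C)cc(OC)cc1OCc1ccccc1
F9 | step 10 | methyl 4-({4-[(2-(benzyloxy)-4-methoxy-6-methylbenzoyl)oxy]-2-methoxy-6-methylbenzoyl}oxy)-2-methoxy-6-methylbenzoate | COC(=O)c1c(C)cc(OC(=O)c2c(C)cc(OC(=O)c3c(C)cc(OC)cc3OCc3ccccc3)cc2OC)cc1OC
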